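In a one-step world starting material and coupling partner make target, and the curve climbs to the charge of the limiting reagent and stays there. These flasks test that picture.

the same everywhere: starting material 0.30 M

| run | coupling partner | remark | time |
|---|---|---|---|
| ash | 0.70 equiv | run made earlier |  |
| maple | 1 equiv | run made earlier |  |
| south-east | 0.700 equiv | a tube with plug flow, the mixed feed as stated, residence time 6.0 d | 6.0 d |
| north | 0.700 equiv (fed, over 3.00 d) | all but coupling partner at the start; coupling partner goes in evenly over 3.00 d, the run ends at 6.0 d | 6.0 d |
| east | 0.700 equiv | everything together in a closed stirred flask, run for 6.0 d | 6.0 d |
| west | 0.700 equiv | a single well-mixed tank run continuously and read at steady state, 6.0 d in it on average |  |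

ash run (percent of the starting material charged): time / d: target / % = 0.625: 38; 1.25: 45; 1.67: 45; 2.50: 43; 3.00: 43; 4.00: 41

maple run (percent of the starting material charged): time / h: target / % = 1.00: 6; 3.00: 17; 5.00: 24; 8.00: 34; 12.0: 42; 15.0: 45

(each reading ± 1.5 percentage points)

- the stated concentrations are those of everything mixed, before any reaction; amounts are the same in each set-up
- the analysis behind the earlier runs scatters by 1.5 percentage points, standard deviation
- the feed brings no volume worth counting
- the earlier runs were made in a closed, stirred flask

- the set-up with the highest amount of target at the outlet or at the end, in percent of the starting material put in ("none" if the first two lie within 2 percentage points) (south-east / north / east / west / none)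
- amount of target at the outlet or at the end, in percent of the starting material put in, south-east
- amount of target at the outlet or at the end, in percent of the starting material put in, north
- amount of target at the outlet or at the end, in percent of the starting material put in, east
- amount of target at the outlet or at the end, in percent of the starting material put in, west

The maple run has equal charges, so its early slope gives a forming time, the time in which target would reach the level of what remains:

forming time = time × share left ÷ share made = 0.660 d

At 0.70 equiv the one-step curve should level off near 70.0%, and at 4.00 d it should stand at 66.2%. The ash run instead reaches a knee of 45% at 1.25 d, which is lower than that level, and then sags to 41%. So the one-step curve stands 25 percentage points above that last reading, a gap I read as target made and lost again. This gap gives the fade time, target held multiplied by the time held and divided by target lost: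

fade time = 43% × 3.38 d ÷ 25 points = 5.77 d

My own reckoning carries the last ash reading forward on this fade time and adds what the one-step curve still gains:

east at 6.0 d = 31.4%

A slice in the south-east tube lives the history of the east flask, so the tube reads the same. In north, the feed reaches its middle at 1.50 d, so my reckoning takes target there as younger by that time, which gives 40.7%.

The forecast names north, with 38% for south-east, 43% for north, 38% for east and 33% for west: “The slow feed probably helps slightly”. For east and north the forecast stands above my 31.4% and 40.7%.

The flasks give 30.7% for south-east, 37.2% for north, 30.7% for east and 31.1% for west, so the best is north.

    target + by-product → side product (k = 0.0589 /M/h)
    starting material + coupling partner → target + by-product (k = 0.210 /M/h)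
    2 starting material → homo dimer (k = 4.40 × 10⁻⁴ /M/h)

At 6.00 d in north, target has a half-life of 4.4 d by its conversion with by-product into side product, shorter than the 12 d of starting material by the forming step. From the end of the feed, the fade time books 20 points of loss in north, and side product grows by 22 points. Read at 10 d, the same north flask is reckoned at 22.1%, its 37.2% carried on the fade time plus the fall of starting material from 32.4% to 28.9%, and it holds 24.6%.

(Readings and results come from a simulation on assumed constants; the scatter is artificial.)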